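The plan cuts both C–N bonds of the pyrrole ring, N1–C2 and N1–C5. What remains, C2–C3–C4–C5, is a straight four-carbon segment substituted only at its ends (formyl carbon on C2, henicosyl chain on C5). It is exactly as oxidised as a 1,3-diyne. One copper-catalysed twofold hydroamination with an acid-cleavable benzylic primary amine therefore forms both C–N bonds and the ring in a single redox-neutral operation that loses no atoms. The precursor is a linear 26-carbon 2,4-diyne whose C1 is a diethyl acetal. It is made by Cadiot–Chodkiewicz coupling of a 23-carbon bromoalkyne with commercial propiolaldehyde diethyl acetal. Wet acid finally unmasks the aldehyde and frees N–H.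

Key step: step 4

Remark: the target is achiral and its side chain is taken as unbranched C21; acetal hydrolysis consumes water, so step 5 is run in wet acid; carbons C2–C5 of the diyne chain become ring atoms C2–C5, so one set of locants serves for both.

Step 1
Reactants: 1 1-bromoicosane; 2 trimethyl(prop-1-yn-1-yl)silane
Product: 4 trimethyl(tricos-1-yn-1-yl)silane, via lithiated silylpropyne 3 (not isolated)
Conditions: 2 (1.3 equiv), n-BuLi, THF, −78 → −20 °C; then 1, DMPU, −20 °C → rt
Reagents that add atoms: none
Why: Propargylic lithiation of the alkynylsilane followed by SN2 alkylation of the primary bromide is a standard three-carbon homologation in which the silyl group directs bond formation to the propargylic rather than the allenic terminus, so it should give the 23-carbon alkyne with its terminus already masked, and the excess of volatile 2 drives the hard-to-separate bromide to full conversion.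

Step 2
Reactants: 4 trimethyl(tricos-1-yn-1-yl)silane
Product: 5 1-bromotricos-1-yne
Conditions: NBS (1.2 equiv), AgNO3 (20 mol %), acetone/CH2Cl2, rt, dark
Reagents that add atoms: N-bromosuccinimide, O=C1CCC(=O)N1Br
Why: Silver-catalysed bromodesilylation of an alkynylsilane with NBS is an ipso-substitution at the silver-activated sp carbon, so it should exchange SiMe3 for Br in one operation and leave the saturated chain untouched.

Step 3
Reactants: 5 1-bromotricos-1-yne; 6 3,3-diethoxyprop-1-yne
Product: 7 1,1-diethoxyhexacosa-2,4-diyne
Conditions: 6 (1.5 equiv), CuCl (10 mol %), NH2OH·HCl (cat.), n-BuNH2, H2O/THF, 0 °C → rt, slow addition of 5 in THF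
Reagents that add atoms: none
Why: In this Cadiot–Chodkiewicz coupling the more acidic acetal alkyne is the partner metalated by copper and is taken in excess while the bromoalkyne is fed in slowly, which should favour the unsymmetrical diyne over either homodimer, and the basic medium cannot harm the acetal.

Step 4
Reactants: 7 1,1-diethoxyhexacosa-2,4-diyne; 8 2,4-dimethoxybenzylamine
Product: 10 2-(diethoxymethyl)-1-(2,4-dimethoxybenzyl)-5-henicosyl-1H-pyrrole, via aminoenyne 9 (not isolated)
Conditions: 8 (3 equiv), CuCl (10 mol %), neat, 100 °C, Ar, sealed tube; then short plug of basic Al2O3
Reagents that add atoms: none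
Why: Monovalent copper binds the diyne as a π-acid and the primary amine adds to an outer sp carbon, preferentially C5 next to the unhindered chain CH2 because the charge building up at C4 is taken up by the adjacent acetal-bearing alkyne, and protodemetalation gives aminoenyne 9. Enamine–imine tautomerism lets 9 adopt the Z geometry, in which the same nitrogen reaches C2 of the remaining copper-bound alkyne; this 5-endo-dig closure forms the only ring, and proton transfer aromatises it without change of oxidation level or loss of atoms. The closest known reaction type is the CuCl-catalysed synthesis of 1,2,5-trisubstituted pyrroles from 1,3-diynes and primary amines (Reisch–Schulte pyrrole synthesis), applied here to an unsymmetrical diyne with two sp3 substituents. No stereocentre is formed. The selectivity needed is regiochemical, with nitrogen on both outer carbons C2 and C5: attack at an inner carbon would place the metal on a carbon not conjugated with the second alkyne and could not lead on to a five-membered ring, and because first attack at C2 would lead to the same pyrrole, the order of the two additions does not matter. The diethyl acetal is inert to the amine, so neither imine formation nor conjugate addition to an ynal can compete, and the unhindered benzylic amine is nucleophilic enough to serve neat in excess.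

Step 5
Reactants: 10 2-(diethoxymethyl)-1-(2,4-dimethoxybenzyl)-5-henicosyl-1H-pyrrole
Product: 12 5-henicosyl-1H-pyrrole-2-carbaldehyde, via N-dimethoxybenzyl aldehyde 11 (not isolated)
Conditions: TFA/CH2Cl2 (1:1), H2O (5 equiv), anisole (10 equiv), 0 → 40 °C
Reagents that add atoms: water, O
Why: Acid-catalysed acetal hydrolysis, fast because the pyrrole nitrogen assists loss of ethanol and with water supplying the carbonyl oxygen, gives 11, a vinylogous formamide whose O-protonated form should release the 2,4-dimethoxybenzyl group by SN1 acidolysis as N-dimethoxybenzyl amides do, with anisole taking up the benzyl group by Friedel–Crafts alkylation while the formyl group deactivates C3 and C4 towards it.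

Compound list
1 | 1-bromoicosane | CCCCCCCCCCCCCCCCCCCCBr | starting material
2 | trimethyl(prop-1-yn-1-yl)silane | CC#C[Si](C)(C)C | starting material
3 | [3-(trimethylsilyl)prop-2-yn-1-yl]lithium | [Li]CC#C[Si](C)(C)C | intermediate
4 | trimethyl(tricos-1-yn-1-yl)silane | CCCCCCCCCCCCCCCCCCCCCC#C[Si](C)(C)C | intermediate
5 | 1-bromotricos-1-yne | CCCCCCCCCCCCCCCCCCCCCC#CBr | intermediate
6 | 3,3-diethoxyprop-1-yne | C#CC(OCC)OCC | starting material
7 | 1,1-diethoxyhexacosa-2,4-diyne | CCCCCCCCCCCCCCCCCCCCCC#CC#CC(OCC)OCC | intermediate
8 | 2,4-dimethoxybenzylamine | NCc1ccc(OC)cc1OC | starting material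
9 | (Z)-N-(2,4-dimethoxybenzyl)-1,1-diethoxyhexacos-4-en-2-yn-5-amine | CCCCCCCCCCCCCCCCCCCCC/C(NCc1ccc(OC)cc1OC)=C/C#CC(OCC)OCC | intermediate
10 | 2-(diethoxymethyl)-1-(2,4-dimethoxybenzyl)-5-henicosyl-1H-pyrrole | CCCCCCCCCCCCCCCCCCCCCc1ccc(C(OCC)OCC)n1Cc1ccc(OC)cc1OC | intermediate
11 | 1-(2,4-dimethoxybenzyl)-5-henicosyl-1H-pyrrole-2-carbaldehyde | CCCCCCCCCCCCCCCCCCCCCc1ccc(C=O)n1Cc1ccc(OC)cc1OC | intermediate
12 | 5-henicosyl-1H-pyrrole-2-carbaldehyde | CCCCCCCCCCCCCCCCCCCCCc1ccc(C=O)[nH]1 | target

Total step count: 5. Longest linear sequence: 5 (1 → 4 → 5 → 7 → 10 → 12).

**Steps most likely to fail**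

**Step 4 carries the most risk.**
- A diyne without aryl activation may take up the amine too slowly. Base-induced isomerisation and oligomerisation of the diyne could then outrun ring formation, or the reaction could stall at the open-chain stage.
- Partial exchange of the acetal for the imine of 8 would be harmless, because step 5 hydrolyses both to the aldehyde.
- The fallback gives up ring construction and decorates an intact pyrrole, using known chemistry only. It sets out from 1.
- Magnesium in THF converts 1 into icosylmagnesium bromide F1. A little more than two equivalents of this reagent are added to commercial pyrrole-2-carbaldehyde, the first equivalent removing N–H. This should give racemic 1-(1H-pyrrol-2-yl)henicosan-1-ol F2, which is used crude.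
- NaBH4 in refluxing 2-propanol should replace the hydroxyl group by hydrogen through elimination and hydride addition, as in the known reduction of 2-acylpyrroles. The product is 2-henicosyl-1H-pyrrole F3.
- Vilsmeier–Haack formylation (POCl3, DMF; then aqueous NaOAc) at the free α-position C5 comes back to the route at 12.

**Step 5 is second.**
- Heterolysis of the N–benzyl bond may be slow, or the benzylic cation may return to C3 or C4 of the ring instead of being captured by anisole.
- The fallback replaces acidolysis by oxidative cleavage. It sets out from 10.
- Brief treatment of 10 with aqueous acetic acid in THF gives 11, which is now isolated.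
- DDQ in wet CH2Cl2 should oxidise the electron-rich benzylic CH2. After water adds, the N–C bond breaks, and the route is rejoined at 12.
- This fallback makes no compound that is missing from the list (entry F0).

**Step 3 is third.**
- Halogen–copper exchange may scramble the partners and lead to homocoupling. Poor mixing of the waxy bromoalkyne with the aqueous amine phase would make this worse.
- The fallback replaces the alkynyl halide cross-coupling by an oxidative coupling of two terminal alkynes. It sets out from 4.
- K2CO3 in MeOH/THF removes the silyl group to give tricos-1-yne F4.
- Glaser–Hay coupling (CuCl, TMEDA, air, CH2Cl2) with a fivefold excess of cheap 6 should statistically favour the cross product.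
- The hydrocarbon dimer and the bis-acetal dimer differ strongly in polarity from the product, so separation should be simple. The route is rejoined at 7.

Further compounds
F1 | step 4 | icosylmagnesium bromide | CCCCCCCCCCCCCCCCCCCC[Mg]Br
F2 | step 4 | (±)-1-(1H-pyrrol-2-yl)henicosan-1-ol | CCCCCCCCCCCCCCCCCCCCC(O)c1ccc[nH]1
F3 | step 4 | 2-henicosyl-1H-pyrrole | CCCCCCCCCCCCCCCCCCCCCc1ccc[nH]1
F0 | step 5 | none | none
F4 | step 3 | tricos-1-yne | CCCCCCCCCCCCCCCCCCCCCC#C
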